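**Strategy**

The pyranone ring (ring B) is cut at C4–C4a and O1–C8a. This leaves a β-hydroxy acid, O1–C2–C3–C4(=O), whose quaternary C2 with its oxygen is C3 of (R)-linalool, and a benzene ring (ring A) with two adjacent reactive carbons. The acid is closed to a β-lactone. An aryl Grignard reagent carrying Mg on C4a and F on C8a, a regiodefined aryne equivalent, opens the lactone at its acyl carbon; the tertiary alkoxide set free then displaces the fluoride, which the new C4 ketone activates. One pot thus inserts ring A into the lactone acyl–oxygen bond and expands the four-membered ring to ring B, with C2 untouched.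

Key step: step 6

Remark: chroman-4-one numbering is used (O1, C2, C3, C4, C4a, C5 to C8, C8a); the target is (R) at C2; (R)-(−)-linalool of high enantiomeric purity and 4-fluoro-3-iodophenol are taken as catalogue compounds.

**Route**

Step 1
Reactants: 1 (R)-(−)-linalool
Product: 2 (R)-3,7-dimethyloct-6-ene-1,3-diol
Conditions: 9-BBN, THF, 0 → 23 °C; then NaOH, H2O2, H2O, 0 → 23 °C
Reagents that add atoms: hydrogen peroxide (OO)
Why: Hydroboration–oxidation: the bulky dialkylborane should add anti-Markovnikov to the monosubstituted vinyl group far faster than to the trisubstituted alkene, and the carbinol stereocentre is not touched.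

Step 2
Reactants: 2 (R)-3,7-dimethyloct-6-ene-1,3-diol
Product: 3 (R)-3-hydroxy-3,7-dimethyloct-6-enoic acid
Conditions: TEMPO (cat.), PhI(OAc)2, MeCN/H2O, 0 → 23 °C
Reagents that add atoms: water (O)
Why: TEMPO/PhI(OAc)2 oxidation in aqueous acetonitrile should take the primary alcohol through the aldehyde hydrate to the carboxylic acid while leaving the tertiary alcohol and the trisubstituted alkene alone.

Step 3
Reactants: 3 (R)-3-hydroxy-3,7-dimethyloct-6-enoic acid
Product: 4 (R)-4-methyl-4-(4-methylpent-3-en-1-yl)oxetan-2-one
Conditions: PhSO2Cl, pyridine, 0 → 5 °C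
Reagents that add atoms: none
Why: Adam β-lactonisation: the sulfonyl chloride activates the carboxyl group as a mixed anhydride that the tertiary hydroxyl attacks, so the C–O bond at the stereocentre is never broken and the configuration is retained.

Step 4
Reactants: 5 4-fluoro-3-iodophenol
Product: 6 2-bromo-4-fluoro-5-iodophenol
Conditions: NBS, i-Pr2NH (cat.), CH2Cl2, 0 °C
Reagents that add atoms: N-bromosuccinimide (O=C1CCC(=O)N1Br)
Why: Electrophilic aromatic bromination: the hydroxyl group directs ortho (para is blocked by fluorine), and of the two ortho positions the one not flanked by the large iodine should react.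

Step 5
Reactants: 6 2-bromo-4-fluoro-5-iodophenol
Product: 7 1-bromo-5-fluoro-4-iodo-2-(methoxymethoxy)benzene
Conditions: MOMCl, i-Pr2NEt, CH2Cl2, 0 → 23 °C
Reagents that add atoms: chloromethyl methyl ether (COCCl)
Why: O-Alkylation of the phenol gives an acetal ether that is inert to Grignard reagents and alkoxides and keeps the C6 oxygen from becoming a ring-deactivating phenoxide in step 6.

Step 6
Reactants: 7 1-bromo-5-fluoro-4-iodo-2-(methoxymethoxy)benzene; 4 (R)-4-methyl-4-(4-methylpent-3-en-1-yl)oxetan-2-one
Product: 10 (R)-7-bromo-6-(methoxymethoxy)-2-methyl-2-(4-methylpent-3-en-1-yl)chroman-4-one, via arylmagnesium chloride 8 (not isolated), via magnesium keto alkoxide 9 (not isolated)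
Conditions: i-PrMgCl·LiCl, THF, −40 °C; add to 4 (slight excess) in THF, −78 → −20 °C; then DMPU, −20 → 40 °C
Reagents that add atoms: none
Why: Iodine–magnesium exchange at −40 °C (the iodide reacts, the bromide does not) gives the 2-fluoroarylmagnesium 8, whose carbanion attacks the strained lactone carbonyl (acyl–oxygen cleavage, since the alkyl carbon is quaternary), forming C4–C4a and releasing the tertiary alkoxide 9. That alkoxide then adds to C8a, now the β-carbon of a vinylogous acyl fluoride, and fluoride leaves (SNAr by addition–elimination), forming O1–C8a and closing ring B in the 6-endo-trig mode. The closest known reaction types are the acyl ring opening of β-lactones by Grignard reagents and the alkoxide SNAr closure of 2-fluoroaryl ketones to chromanones and xanthones, here run in one pot as a formal insertion of a 1,2-arylene into the lactone acyl–oxygen bond. No stereocentre is made: C2 is carried from 4 with retention because none of its four bonds is made or broken. The step needs regioselectivity (oxygen on C8a, acyl on C4a), which a free 4,5-disubstituted aryne would not give and which the fixed positions of iodine and fluorine in 7 secure, and it needs mono-addition, favoured by adding 8 to an excess of the lactone, which is far more electrophilic than the chelated alkoxy ketone 9.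

Step 7
Reactants: 10 (R)-7-bromo-6-(methoxymethoxy)-2-methyl-2-(4-methylpent-3-en-1-yl)chroman-4-one
Product: 11 (R)-7-bromo-2-(4-hydroxy-4-methylpentyl)-6-(methoxymethoxy)-2-methylchroman-4-one
Conditions: Co(acac)2 (cat.), PhSiH3, O2 (1 atm), THF, 23 °C
Reagents that add atoms: dioxygen (O=O)
Why: Mukaiyama hydration: hydrogen-atom transfer from a cobalt hydride to the trisubstituted alkene should give the tertiary radical, which is trapped by O2 and reduced to the Markovnikov tertiary alcohol, with the aryl bromide, ketone and acetal as spectators.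

Step 8
Reactants: 11 (R)-7-bromo-2-(4-hydroxy-4-methylpentyl)-6-(methoxymethoxy)-2-methylchroman-4-one
Product: 12 (R)-7-bromo-6-hydroxy-2-(4-hydroxy-4-methylpentyl)-2-methylchroman-4-one
Conditions: HCl (cat.), MeOH, 40 °C
Reagents that add atoms: none
Why: Acid-catalysed transacetalisation to methanol should cleave the aryl methoxymethyl ether, and the 2,2-dialkylchromanone is configurationally stable to acid because ring opening would need a base-induced β-elimination.

**Compound list**

1 | (R)-(−)-linalool, (R)-3,7-dimethylocta-1,6-dien-3-ol | CC(C)=CCC[C@@](C)(O)C=C | starting material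
2 | (R)-3,7-dimethyloct-6-ene-1,3-diol | CC(C)=CCC[C@@](C)(O)CCO | intermediate
3 | (R)-3-hydroxy-3,7-dimethyloct-6-enoic acid | CC(C)=CCC[C@@](C)(O)CC(=O)O | intermediate
4 | (R)-4-methyl-4-(4-methylpent-3-en-1-yl)oxetan-2-one | CC(C)=CCC[C@]1(C)CC(=O)O1 | intermediate
5 | 4-fluoro-3-iodophenol | Oc1ccc(F)c(I)c1 | starting material
6 | 2-bromo-4-fluoro-5-iodophenol | Oc1cc(I)c(F)cc1Br | intermediate
7 | 1-bromo-5-fluoro-4-iodo-2-(methoxymethoxy)benzene | COCOc1cc(I)c(F)cc1Br | intermediate
8 | [4-bromo-2-fluoro-5-(methoxymethoxy)phenyl]magnesium chloride (not isolated) | COCOc1cc([Mg]Cl)c(F)cc1Br | intermediate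
9 | chloromagnesium (R)-1-[4-bromo-2-fluoro-5-(methoxymethoxy)phenyl]-3,7-dimethyl-1-oxooct-6-en-3-olate (not isolated) | CC(C)=CCC[C@@](C)(O[Mg]Cl)CC(=O)c1cc(OCOC)c(Br)cc1F | intermediate
10 | (R)-7-bromo-6-(methoxymethoxy)-2-methyl-2-(4-methylpent-3-en-1-yl)chroman-4-one | CC(C)=CCC[C@]1(C)CC(=O)c2cc(OCOC)c(Br)cc2O1 | intermediate
11 | (R)-7-bromo-2-(4-hydroxy-4-methylpentyl)-6-(methoxymethoxy)-2-methylchroman-4-one | CC(C)(O)CCC[C@]1(C)CC(=O)c2cc(OCOC)c(Br)cc2O1 | intermediate
12 | (R)-7-bromo-6-hydroxy-2-(4-hydroxy-4-methylpentyl)-2-methylchroman-4-one | CC(C)(O)CCC[C@]1(C)CC(=O)c2cc(O)c(Br)cc2O1 | target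

**Count**

Total steps: 8. Longest linear sequence: 6 steps (steps 1, 2, 3, 6, 7, 8).

**Steps most likely to fail**

Step 6. Three processes may compete: a second aryl transfer to the ketone as soon as the lactone collapses, retro-aldol cleavage of the tertiary aldolate before the weakly nucleophilic magnesium alkoxide closes the ring, and loss of MgClF from unreacted 8 to an aryne on warming. The fallback sets out from 4 and 7 and comes back at 10. Lactone 4 is opened with MeNH(OMe)·HCl and Me2AlCl to the Weinreb amide (R)-3-hydroxy-N-methoxy-N,3,7-trimethyloct-6-enamide F1. Its hydroxyl is deprotonated with i-PrMgCl, and 8, made from 7 as before, is added at −40 °C; the reaction should stop at the chelated tetrahedral adduct and give, after aqueous work-up, the isolated hydroxy ketone (R)-1-[4-bromo-2-fluoro-5-(methoxymethoxy)phenyl]-3-hydroxy-3,7-dimethyloct-6-en-1-one F2. Ring closure is then run as a separate SNAr step with KN(SiMe3)2 in THF/DMF, −40 → 0 °C, to give 10.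

Step 7. The intermediate peroxide may be reduced incompletely, or radical reduction may reach the aryl ketone. The fallback sets out from 10 and comes back at 12, using an ionic Markovnikov route. HCl (4 M in dioxane), CH2Cl2, 0 °C should add to the trisubstituted alkene and cleave the acetal at the same time, giving the tertiary chloride (R)-7-bromo-2-(4-chloro-4-methylpentyl)-6-hydroxy-2-methylchroman-4-one F3. Silver-assisted solvolysis (AgNO3, acetone/H2O, 23 °C) should then give 12 directly, so that step 8 is not needed.

Step 8. Acid may ionise the side-chain tertiary alcohol (elimination or methyl ether formation) in competition with acetal cleavage. The fallback sets out from 10 and comes back at 12; it removes the acetal before the tertiary alcohol exists. HCl (cat.), MeOH on 10 should give the phenol (R)-7-bromo-6-hydroxy-2-methyl-2-(4-methylpent-3-en-1-yl)chroman-4-one F4. TBSCl and imidazole in DMF give the silyl ether (R)-7-bromo-6-[(tert-butyldimethylsilyl)oxy]-2-methyl-2-(4-methylpent-3-en-1-yl)chroman-4-one F5. Hydration as in step 7 gives (R)-7-bromo-6-[(tert-butyldimethylsilyl)oxy]-2-(4-hydroxy-4-methylpentyl)-2-methylchroman-4-one F6, and Bu4NF buffered with AcOH in THF at 0 °C should release 12 under near-neutral conditions.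

**Further compounds**

F1 | step 6 | (R)-3-hydroxy-N-methoxy-N,3,7-trimethyloct-6-enamide | CC(C)=CCC[C@@](C)(O)CC(=O)N(C)OC
F2 | step 6 | (R)-1-[4-bromo-2-fluoro-5-(methoxymethoxy)phenyl]-3-hydroxy-3,7-dimethyloct-6-en-1-one | CC(C)=CCC[C@@](C)(O)CC(=O)c1cc(OCOC)c(Br)cc1F
F3 | step 7 | (R)-7-bromo-2-(4-chloro-4-methylpentyl)-6-hydroxy-2-methylchroman-4-one | CC(C)(Cl)CCC[C@]1(C)CC(=O)c2cc(O)c(Br)cc2O1
F4 | step 8 | (R)-7-bromo-6-hydroxy-2-methyl-2-(4-methylpent-3-en-1-yl)chroman-4-one | CC(C)=CCC[C@]1(C)CC(=O)c2cc(O)c(Br)cc2O1
F5 | step 8 | (R)-7-bromo-6-[(tert-butyldimethylsilyl)oxy]-2-methyl-2-(4-methylpent-3-en-1-yl)chroman-4-one | CC(C)=CCC[C@]1(C)CC(=O)c2cc(O[Si](C)(C)C(C)(C)C)c(Br)cc2O1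
F6 | step 8 | (R)-7-bromo-6-[(tert-butyldimethylsilyl)oxy]-2-(4-hydroxy-4-methylpentyl)-2-methylchroman-4-one | CC(C)(O)CCC[C@]1(C)CC(=O)c2cc(O[Si](C)(C)C(C)(C)C)c(Br)cc2O1
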